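**Retrosynthetic overview**
1. Lukianol B comes from its tri-O-methyl ether by a final global O-demethylation; the iodine is already in place at that stage.
2. The tri-O-methyl ether is cut into a monocyclic N-(3-arylpropargyl)-1,4-oxazine-2,3-dione and (3-iodo-4-methoxyphenyl)boronic acid. One nickel-catalysed arylative cyclisation forms the C7–aryl bond and the C8–C8a bond, and loss of water gives the aromatic pyrrole.
3. Enabling feature: in the pyrrole ring (N5, C6, C7, C8, C8a), C7=C8 carries two cis aryl groups, C6 is the only CH, and C8a bears both N5 and the lactone carbonyl C1. Read backwards, C7≡C8 is an aryl alkyne, C6 a propargylic CH2 and C8a the amide carbonyl of a cyclic oxamate, which sits at the same oxidation level as the pyrrole plus water.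
4. The oxazinedione comes from oxalyl chloride and an N-propargyl α-amino ketone, which comes from an alkynyl amine (Sonogashira coupling) and a phenacyl bromide. The boronic acid comes from the amino boronic acid by Sandmeyer iodination.
5. Ring order: oxazinone ring A first (step 3), pyrrole ring B last (step 5). The three benzene rings are bought.

Key step: step 5

Remark: positions follow 1H-pyrrolo[2,1-c][1,4]oxazin-1-one (C1 carbonyl, O2, C3, C4, N5, C6, C7, C8, C8a). The target has no stereocentre. The one stereocentre that arises on the way (C8a of the hemiaminal in the key step) is racemic and is erased in the same flask.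

Step 1
Reactants: 1 4-iodoanisole; 2 propargylamine
Product: 3 3-(4-methoxyphenyl)prop-2-yn-1-amine
Conditions: PdCl2(PPh3)2 (2 mol %), CuI (4 mol %), Et3N, THF, rt
Reagents that add atoms: none
Why: Sonogashira coupling of an aryl iodide with a terminal alkyne runs at room temperature and tolerates the free primary amine.

Step 2
Reactants: 3 3-(4-methoxyphenyl)prop-2-yn-1-amine; 4 2-bromo-1-(4-methoxyphenyl)ethan-1-one
Product: 5 1-(4-methoxyphenyl)-2-{[3-(4-methoxyphenyl)prop-2-yn-1-yl]amino}ethan-1-one
Conditions: 3 (3 equiv, excess recovered), NaHCO3, MeCN, 0 °C; product carried on at once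
Reagents that add atoms: none
Why: SN2 N-alkylation of a primary amine by a very reactive α-bromo ketone, in which the excess of amine and the low temperature should hold back a second alkylation and immediate use avoids self-condensation of the α-amino ketone.

Step 3
Reactants: 5 1-(4-methoxyphenyl)-2-{[3-(4-methoxyphenyl)prop-2-yn-1-yl]amino}ethan-1-one
Product: 7 6-(4-methoxyphenyl)-4-[3-(4-methoxyphenyl)prop-2-yn-1-yl]-2H-1,4-oxazine-2,3(4H)-dione, via oxamoyl chloride 6 (not isolated)
Conditions: (COCl)2 (3 equiv), CH2Cl2, −78 °C, slow addition of 5 + Et3N (1 equiv); excess (COCl)2 evaporated; then Et3N (1.2 equiv), DMAP (cat.), CH2Cl2, 0 °C to rt; moisture excluded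
Reagents that add atoms: oxalyl chloride, O=C(Cl)C(=O)Cl
Why: N-acylation under inverse addition (which avoids the bis-amide) gives 6, and its acid chloride is then taken by the enolate oxygen of the neighbouring aryl ketone in a 6-exo-trig enol-lactonisation, the only closure open to it because C-acylation would give a four-membered ring.

Step 4
Reactants: 8 (3-amino-4-methoxyphenyl)boronic acid
Product: 10 (3-iodo-4-methoxyphenyl)boronic acid, via diazonium chloride 9 (not isolated)
Conditions: NaNO2, aq. HCl, 0 °C; then KI, 0 °C to rt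
Reagents that add atoms: potassium iodide, [K+].[I-]; sodium nitrite, [Na+].[O-]N=O (its nitrogen stands in 9 only); hydrogen chloride, Cl (its chloride stands in 9 only)
Why: Sandmeyer-type diazotisation–iodination replaces the amino group ipso, which places iodine ortho to the methoxy group and meta to boron without an electrophilic iodination that could attack the C–B bond.

Step 5
Reactants: 7 6-(4-methoxyphenyl)-4-[3-(4-methoxyphenyl)prop-2-yn-1-yl]-2H-1,4-oxazine-2,3(4H)-dione; 10 (3-iodo-4-methoxyphenyl)boronic acid
Product: 12 7-(3-iodo-4-methoxyphenyl)-3,8-bis(4-methoxyphenyl)-1H-pyrrolo[2,1-c][1,4]oxazin-1-one (tri-O-methyl-lukianol B), via hemiaminal 11 (not isolated)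
Conditions: Ni(OAc)2·4H2O (10 mol %), 2-[2-(diphenylphosphino)ethyl]pyridine (10 mol %), 10 (2 equiv), CF3CH2OH, 80 °C
Reagents that add atoms: none
Why: Proposed new method: transmetallation of 10 to the divalent nickel acetate complex gives an arylnickel species that adds syn across the alkyne of 7 and so forms the C7–aryl bond, the aryl going to the CH2-bearing carbon and nickel to the anisyl-bearing carbon (future C8) because the aryl substituent stabilises the adjacent C–Ni bond. Reversible E/Z isomerisation of this alkenylnickel brings C8 cis to the CH2–N arm, C8 then attacks the amide carbonyl C3 of the oxazinedione in a 5-exo-trig closure of ring B (C8–C8a bond), protonolysis of the nickel alkoxide by CF3CH2OH frees hemiaminal 11 and the catalyst, and 11 loses water (C8a–OH and one C6–H) under the driving force of pyrrole aromaticity, the whole sequence being redox-neutral. The closest known reaction type is the nickel-catalysed anti-carbometallative arylative cyclisation of N-sulfonyl-N-propargyl amides with arylboronic acids to 2,3,4-trisubstituted pyrroles; new is the amide partner, a cyclic enol oxamate, whose C3 carbonyl is activated by the vicinal lactone carbonyl C2 and by drain of the nitrogen lone pair into the C5=C6 enol-ester double bond, much as a sulfonyl group does. Site selectivity is secured by ring A itself: attack at C2 would have to build a bridged bicycle with a twisted bridgehead amide, and the aryl ketone that would otherwise offer a competing six-membered closure is masked as the enol ester. The only new stereocentre, C8a of 11, is under no control, forms as the racemate and vanishes on dehydration. The aryl C–I bond should persist because nickel stays divalent through the whole cycle, no base or reductant is present, and the iodide is electron-rich and flanked by the methoxy group.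

Step 6
Reactants: 12 7-(3-iodo-4-methoxyphenyl)-3,8-bis(4-methoxyphenyl)-1H-pyrrolo[2,1-c][1,4]oxazin-1-one
Product: 13 lukianol B, 7-(4-hydroxy-3-iodophenyl)-3,8-bis(4-hydroxyphenyl)-1H-pyrrolo[2,1-c][1,4]oxazin-1-one
Conditions: BBr3 (9 equiv), CH2Cl2, −78 °C to rt; then H2O, 0 °C
Reagents that add atoms: none
Why: Lewis-acid cleavage of aryl methyl ethers with BBr3 should remove all three methyl groups at or below room temperature, conditions that aryl iodides and the enol lactone of this ring system withstand.

**Compound list**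
1 | 4-iodoanisole | COc1ccc(I)cc1 | starting material
2 | propargylamine (prop-2-yn-1-amine) | C#CCN | starting material
3 | 3-(4-methoxyphenyl)prop-2-yn-1-amine | COc1ccc(C#CCN)cc1 | intermediate
4 | 2-bromo-1-(4-methoxyphenyl)ethan-1-one | COc1ccc(C(=O)CBr)cc1 | starting material
5 | 1-(4-methoxyphenyl)-2-{[3-(4-methoxyphenyl)prop-2-yn-1-yl]amino}ethan-1-one | COc1ccc(C#CCNCC(=O)c2ccc(OC)cc2)cc1 | intermediate
6 | 2-{[2-(4-methoxyphenyl)-2-oxoethyl][3-(4-methoxyphenyl)prop-2-yn-1-yl]amino}-2-oxoacetyl chloride (not isolated) | COc1ccc(C#CCN(CC(=O)c2ccc(OC)cc2)C(=O)C(=O)Cl)cc1 | intermediate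
7 | 6-(4-methoxyphenyl)-4-[3-(4-methoxyphenyl)prop-2-yn-1-yl]-2H-1,4-oxazine-2,3(4H)-dione | COc1ccc(C#CCN2C=C(c3ccc(OC)cc3)OC(=O)C2=O)cc1 | intermediate
8 | (3-amino-4-methoxyphenyl)boronic acid | COc1ccc(B(O)O)cc1N | starting material
9 | 5-borono-2-methoxybenzenediazonium chloride (not isolated) | COc1ccc(B(O)O)cc1[N+]#N.[Cl-] | intermediate
10 | (3-iodo-4-methoxyphenyl)boronic acid | COc1ccc(B(O)O)cc1I | intermediate
11 | 8a-hydroxy-7-(3-iodo-4-methoxyphenyl)-3,8-bis(4-methoxyphenyl)-6,8a-dihydro-1H-pyrrolo[2,1-c][1,4]oxazin-1-one (racemic, not isolated) | COc1ccc(cc1)C1=C(c2ccc(OC)c(I)c2)CN2C=C(c3ccc(OC)cc3)OC(=O)C12O | intermediate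
12 | 7-(3-iodo-4-methoxyphenyl)-3,8-bis(4-methoxyphenyl)-1H-pyrrolo[2,1-c][1,4]oxazin-1-one | O=c1oc(-c2ccc(OC)cc2)cn2cc(-c3ccc(OC)c(I)c3)c(-c3ccc(OC)cc3)c12 | intermediate
13 | lukianol B | O=c1oc(-c2ccc(O)cc2)cn2cc(-c3ccc(O)c(I)c3)c(-c3ccc(O)cc3)c12 | target

**Total step count:** 6. **Longest linear sequence:** 5 steps (1, 2, 3, 5, 6).

**Steps most likely to fail**

Step 5. What may go wrong:
- The enol-oxamate ring may open solvolytically through CF3CH2OH or through water released by the boronic acid before the alkenylnickel closes.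
- Slow E/Z isomerisation may end in plain hydroarylation of the alkyne.
- Traces of zerovalent nickel may erode the C–I bond.

The fallback keeps the pyrrole formation inside the documented N-sulfonyl alkynamide class and closes the lactone afterwards. It sets out from 3 and comes back at 12. Sulfonylation of 3 (TsCl, pyridine) should give N-[3-(4-methoxyphenyl)prop-2-yn-1-yl]-4-methylbenzenesulfonamide F1. Acylation with methyl chlorooxoacetate (Et3N, DMAP, CH2Cl2) should give methyl 2-{[3-(4-methoxyphenyl)prop-2-yn-1-yl](4-methylbenzenesulfonyl)amino}-2-oxoacetate F2. The known nickel-catalysed arylative cyclisation of N-tosyl alkynamides, run with 10 (Ni(OAc)2·4H2O, the same P,N ligand, CF3CH2OH, 80 °C), should give methyl 4-(3-iodo-4-methoxyphenyl)-3-(4-methoxyphenyl)-1-(4-methylbenzenesulfonyl)-1H-pyrrole-2-carboxylate F3. TBAF in THF should remove the sulfonyl group to give methyl 4-(3-iodo-4-methoxyphenyl)-3-(4-methoxyphenyl)-1H-pyrrole-2-carboxylate F4. N-alkylation with 4 (K2CO3, DMF) should give methyl 4-(3-iodo-4-methoxyphenyl)-3-(4-methoxyphenyl)-1-[2-(4-methoxyphenyl)-2-oxoethyl]-1H-pyrrole-2-carboxylate F5. Saponification (LiOH, THF/H2O) should give 4-(3-iodo-4-methoxyphenyl)-3-(4-methoxyphenyl)-1-[2-(4-methoxyphenyl)-2-oxoethyl]-1H-pyrrole-2-carboxylic acid F6. Enol-lactonisation (Ac2O, NaOAc, heat) then rejoins the route at 12.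

Step 3. What may go wrong:
- Two amine molecules may be acylated by one oxalyl chloride.
- The oxamoyl chloride may lose carbon monoxide.
- The activated enol ester may hydrolyse during isolation.

The fallback replaces the one-flask closure by a stepwise build-up with a dehydrative ring closure. It sets out from 5 and comes back at 7. Acylation of 5 with methyl chlorooxoacetate (Et3N, CH2Cl2, 0 °C) should give methyl 2-{[2-(4-methoxyphenyl)-2-oxoethyl][3-(4-methoxyphenyl)prop-2-yn-1-yl]amino}-2-oxoacetate F7. Mild saponification (LiOH, THF/H2O, 0 °C) should give 2-{[2-(4-methoxyphenyl)-2-oxoethyl][3-(4-methoxyphenyl)prop-2-yn-1-yl]amino}-2-oxoacetic acid F8. Ac2O/NaOAc should then close the enol lactone through the mixed anhydride to give 7, which crystallises from the anhydrous medium.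

Step 2. What may go wrong:
- The product amine may be alkylated a second time.
- The free α-amino ketone may self-condense or oxidise in air.

The fallback is a Fukuyama amine synthesis, which makes monoalkylation structural rather than statistical. It sets out from 3 and comes back at 5. 2-Nitrobenzenesulfonyl chloride (Et3N, CH2Cl2) should give N-[3-(4-methoxyphenyl)prop-2-yn-1-yl]-2-nitrobenzenesulfonamide F9. Alkylation with 4 (K2CO3, DMF, rt) should give N-[2-(4-methoxyphenyl)-2-oxoethyl]-N-[3-(4-methoxyphenyl)prop-2-yn-1-yl]-2-nitrobenzenesulfonamide F10. Thiophenol/K2CO3 in DMF should then release 5.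

**Further compounds**
F1 | step 5 | N-[3-(4-methoxyphenyl)prop-2-yn-1-yl]-4-methylbenzenesulfonamide | COc1ccc(C#CCNS(=O)(=O)c2ccc(C)cc2)cc1
F2 | step 5 | methyl 2-{[3-(4-methoxyphenyl)prop-2-yn-1-yl](4-methylbenzenesulfonyl)amino}-2-oxoacetate | COC(=O)C(=O)N(CC#Cc1ccc(OC)cc1)S(=O)(=O)c1ccc(C)cc1
F3 | step 5 | methyl 4-(3-iodo-4-methoxyphenyl)-3-(4-methoxyphenyl)-1-(4-methylbenzenesulfonyl)-1H-pyrrole-2-carboxylate | COC(=O)c1c(-c2ccc(OC)cc2)c(-c2ccc(OC)c(I)c2)cn1S(=O)(=O)c1ccc(C)cc1
F4 | step 5 | methyl 4-(3-iodo-4-methoxyphenyl)-3-(4-methoxyphenyl)-1H-pyrrole-2-carboxylate | COC(=O)c1[nH]cc(-c2ccc(OC)c(I)c2)c1-c1ccc(OC)cc1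
F5 | step 5 | methyl 4-(3-iodo-4-methoxyphenyl)-3-(4-methoxyphenyl)-1-[2-(4-methoxyphenyl)-2-oxoethyl]-1H-pyrrole-2-carboxylate | COC(=O)c1c(-c2ccc(OC)cc2)c(-c2ccc(OC)c(I)c2)cn1CC(=O)c1ccc(OC)cc1
F6 | step 5 | 4-(3-iodo-4-methoxyphenyl)-3-(4-methoxyphenyl)-1-[2-(4-methoxyphenyl)-2-oxoethyl]-1H-pyrrole-2-carboxylic acid | OC(=O)c1c(-c2ccc(OC)cc2)c(-c2ccc(OC)c(I)c2)cn1CC(=O)c1ccc(OC)cc1
F7 | step 3 | methyl 2-{[2-(4-methoxyphenyl)-2-oxoethyl][3-(4-methoxyphenyl)prop-2-yn-1-yl]amino}-2-oxoacetate | COC(=O)C(=O)N(CC#Cc1ccc(OC)cc1)CC(=O)c1ccc(OC)cc1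
F8 | step 3 | 2-{[2-(4-methoxyphenyl)-2-oxoethyl][3-(4-methoxyphenyl)prop-2-yn-1-yl]amino}-2-oxoacetic acid | OC(=O)C(=O)N(CC#Cc1ccc(OC)cc1)CC(=O)c1ccc(OC)cc1
F9 | step 2 | N-[3-(4-methoxyphenyl)prop-2-yn-1-yl]-2-nitrobenzenesulfonamide | COc1ccc(C#CCNS(=O)(=O)c2ccccc2[N+](=O)[O-])cc1
F10 | step 2 | N-[2-(4-methoxyphenyl)-2-oxoethyl]-N-[3-(4-methoxyphenyl)prop-2-yn-1-yl]-2-nitrobenzenesulfonamide | COc1ccc(C#CCN(CC(=O)c2ccc(OC)cc2)S(=O)(=O)c2ccccc2[N+](=O)[O-])cc1
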